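Ring A (the cyclopentane C1–C5, daucane numbering) is closed last across its only unfunctionalised edge, C2–C3. The key step exploits the 1,4-relationship between C2 and the oxygen-bearing C4 around the quaternary carbon C1: with C4 as an acetyl ketone and C2 as a non-enolisable formyl group on C1, a single aldol cyclodehydration converts a monocyclic cycloheptenone (ring B) into the trans-fused hydroazulene enone. The precursor is built on an (S)-4-silyloxy-2,6-dimethylcyclohepta-2,6-dienone, whose one stereocentre (C6) directs anti vinyl addition at C5 and trans hydroxymethylation at C1; isopropyl addition, C10 reduction with inversion and two acylations complete the target.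

Key step: step 10

Remark: locants are those of the daucane skeleton (C1 methyl-bearing ring-fusion carbon, C2/C3 ring A methylenes, C4 isopropyl carbinol, C5 ring-fusion CH, C6 aroyloxy carbon, C7 CH2, C8 methyl-bearing alkene carbon, C9 alkene CH, C10 angeloyloxy carbon); β is the face of the C1 methyl group and α the face of H-5; the facial sense of the catalyst in step 1 is assigned by analogy with aromatic aldehydes.

Step 1
Reactants: 1 acrolein; 2 2-methylallylboronic acid pinacol ester
Product: 3 (S)-5-methylhexa-1,5-dien-3-ol
Conditions: (S)-TRIP [(S)-3,3′-bis(2,4,6-triisopropylphenyl)-1,1′-binaphthyl-2,2′-diyl hydrogen phosphate] (5 mol %), 4 Å MS, toluene, −30 °C; aq. NaHCO3 work-up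
Reagents that add atoms: none
Why: Chiral phosphoric acid-catalysed allylboration of an aldehyde through a closed chair transition state, in which the (S)-catalyst is expected to direct the methallyl group to the Si face of acrolein and so set C6, the only stereocentre brought in from outside, as S.

Step 2
Reactants: 3 (S)-5-methylhexa-1,5-dien-3-ol
Product: 4 (S)-5-methylhexa-1,5-dien-3-yl acrylate
Conditions: acryloyl chloride, Et3N, DMAP (cat.), CH2Cl2, 0 °C
Reagents that add atoms: acryloyl chloride, C=CC(Cl)=O
Why: DMAP-catalysed O-acylation of the secondary allylic alcohol with an acid chloride, which leaves the stereocentre untouched.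

Step 3
Reactants: 4 (S)-5-methylhexa-1,5-dien-3-yl acrylate
Product: 5 (S)-4-methyl-6-vinyl-5,6-dihydro-2H-pyran-2-one
Conditions: second-generation Grubbs catalyst (5 mol %), CH2Cl2 (5 mM), reflux
Reagents that add atoms: none
Why: Ring-closing metathesis of the acrylate with the 1,1-disubstituted alkene should give the six-membered trisubstituted enoate and thereby lock the C8=C9 bond in the Z geometry needed later, the alternative butenolide closure on the allylic vinyl group being disfavoured by ring strain at this temperature.

Step 4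
Reactants: 5 (S)-4-methyl-6-vinyl-5,6-dihydro-2H-pyran-2-one
Product: 6 (4Z,7S)-7-hydroxy-2,5-dimethylnona-1,4,8-trien-3-one
Conditions: isopropenylmagnesium bromide (1.2 equiv), THF, −78 °C; aq. NH4Cl at −78 °C
Reagents that add atoms: isopropenylmagnesium bromide, CC(=C)[Mg]Br
Why: 1,2-Addition of an alkenyl Grignard reagent to a lactone, held at the ketone stage because the tetrahedral magnesium lactolate persists at low temperature and the β,β-disubstituted enoate resists conjugate addition; ring opening on quench frees the C6 alcohol and keeps the Z enone.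

Step 5
Reactants: 6 (4Z,7S)-7-hydroxy-2,5-dimethylnona-1,4,8-trien-3-one
Product: 7 (4Z,7S)-7-(tert-butyldimethylsilyloxy)-2,5-dimethylnona-1,4,8-trien-3-one
Conditions: TBSCl, imidazole, DMF, rt
Reagents that add atoms: tert-butyldimethylsilyl chloride, CC(C)(C)[Si](C)(C)Cl
Why: Imidazole-mediated silylation of the secondary alcohol drains the lactol/hydroxy ketone equilibrium into the open form and installs the bulky γ-substituent that will steer the conjugate addition.

Step 6
Reactants: 7 (4Z,7S)-7-(tert-butyldimethylsilyloxy)-2,5-dimethylnona-1,4,8-trien-3-one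
Product: 8 (S)-4-(tert-butyldimethylsilyloxy)-2,6-dimethylcyclohepta-2,6-dien-1-one
Conditions: second-generation Hoveyda–Grubbs catalyst (5 mol %), toluene (5 mM), 80 °C
Reagents that add atoms: none
Why: Ring-closing metathesis of the isopropenyl ketone with the terminal vinyl group closes ring B as a 2-methyl enone, the inert trisubstituted Z enone alkene only holding the two reacting ends within reach.

Step 7
Reactants: 8 (S)-4-(tert-butyldimethylsilyloxy)-2,6-dimethylcyclohepta-2,6-dien-1-one
Product: 10 5-(tert-butyldimethylsilyloxy)-7-(hydroxymethyl)-3,7-dimethyl-6-vinylcyclohept-2-en-1-one (6α-OTBS; 5β-vinyl; 1β-CH3; 1α-CH2OH), via bromomagnesium enolate 9 (not isolated)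
Conditions: CH2=CHMgBr (1.5 equiv), CuBr·SMe2 (15 mol %), THF, −78 → −40 °C; then CH2O (gas), −78 → −30 °C; aq. NH4Cl
Reagents that add atoms: vinylmagnesium bromide, C=C[Mg]Br; formaldehyde, C=O
Why: Copper-catalysed conjugate addition of the Grignard reagent to the less substituted enone terminus (C5; C8 is β,β-disubstituted) anti to the C6 silyloxy group sets C5, and aldol trapping of the enolate by formaldehyde on the face opposite the new vinyl group sets the quaternary C1 (tandem conjugate addition–hydroxymethylation).

Step 8
Reactants: 10 hydroxymethyl ketone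
Product: 11 3-(tert-butyldimethylsilyloxy)-1,5-dimethyl-7-oxo-2-vinylcyclohept-5-ene-1-carbaldehyde (6α-OTBS; 5β-vinyl; 1β-CH3; 1α-CHO)
Conditions: Dess–Martin periodinane, NaHCO3, CH2Cl2, 0 °C → rt
Reagents that add atoms: none
Why: Dess–Martin oxidation of the neopentyl primary alcohol to the non-enolisable aldehyde under buffered, non-basic conditions that avoid retro-aldol loss of formaldehyde.

Step 9
Reactants: 11 vinyl keto aldehyde
Product: 12 2-acetyl-3-(tert-butyldimethylsilyloxy)-1,5-dimethyl-7-oxocyclohept-5-ene-1-carbaldehyde (6α-OTBS; 5β-acetyl; 1β-CH3; 1α-CHO)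
Conditions: PdCl2 (10 mol %), CuCl, O2 (1 atm), DMF/H2O (7:1), rt
Reagents that add atoms: water, O
Why: Tsuji–Wacker oxidation of the terminal vinyl group with Markovnikov regiochemistry gives the methyl ketone, as is known for 2,2-disubstituted pent-4-enals, while the trisubstituted enone alkene is inert.

Step 10
Reactants: 12 acetyl keto aldehyde
Product: 14 6α-(tert-butyldimethylsilyloxy)-11,12,13-trinordauca-2,8-diene-4,10-dione (trans-fused; 1β-CH3; 5α-H), via β-hydroxy ketone 13 (not isolated)
Conditions: t-BuOK (0.3 equiv), t-BuOH/THF, 0 °C → rt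
Reagents that add atoms: none
Why: tert-Butoxide reversibly generates the methyl-ketone enolate (C3), which adds to the non-enolisable C2 aldehyde on the quaternary carbon C1, and E1cB loss of water from aldol 13 then gives the conjugated cyclopentenone irreversibly. The closest known reaction type is the intramolecular aldol condensation of 2,2-disubstituted 4-oxopentanals to 4,4-disubstituted cyclopent-2-enones. Ring A closes in the 5-(enolendo)-exo-trig mode through the single new C2–C3 bond. No stereocentre is created: C1, C5 and C6 are carried through, so the trans ring fusion is already fixed by step 7. The step needs chemoselectivity for the aldehyde over the C10 enone carbonyl and enolisation at C3 instead of C5; the aldehyde is the most electrophilic carbonyl, the bridged aldol at C10 cannot dehydrate and reverts, and the methyl group is the most accessible acidic site. The hindered, substoichiometric base at low temperature is chosen to keep deformylation of the β-keto aldehyde and epimerisation at C5 slower than ring closure.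

Step 11
Reactants: 14 enedione
Product: 15 6α-(tert-butyldimethylsilyloxy)-11,12,13-trinordauc-8-ene-4,10-dione
Conditions: [(Ph3P)CuH]6, H2O (2 equiv), benzene, rt
Reagents that add atoms: none
Why: Conjugate reduction by the copper hydride should be selective for the cyclopentenone, whose β-carbon (C2) carries only hydrogen, over the β,β-disubstituted cycloheptenone, and it leaves both carbonyl groups intact.

Step 12
Reactants: 15 diketone
Product: 16 6α-(tert-butyldimethylsilyloxy)-4β-hydroxydauc-8-en-10-one
Conditions: i-PrMgCl, CeCl3 (anhydrous), THF, −78 °C; aq. NH4Cl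
Reagents that add atoms: isopropylmagnesium chloride, CC(C)[Mg]Cl
Why: 1,2-Addition of the weakly basic organocerium reagent (which suppresses enolisation and β-hydride reduction) to the cyclopentanone, far more electrophilic than the hindered conjugated C10 ketone, from the α face anti to the angular C1 methyl group that is 1,3 to C4, which sets the 4β-hydroxy-4α-isopropyl centre.

Step 13
Reactants: 16 hydroxy enone
Product: 17 6α-(tert-butyldimethylsilyloxy)dauc-8-ene-4β,10β-diol
Conditions: NaBH4, CeCl3·7H2O, MeOH, −40 °C
Reagents that add atoms: none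
Why: Luche 1,2-reduction of the enone, in which hydride should arrive axially from the α face, anti to the pseudo-axial C1 methyl group next to the carbonyl, so that the 10β (equatorial) allylic alcohol is expected.

Step 14
Reactants: 17 4β,10β-diol; 18 angelic acid
Product: 19 10α-angeloyloxy-6α-(tert-butyldimethylsilyloxy)dauc-8-en-4β-ol
Conditions: PPh3, DIAD, toluene, 0 → 40 °C
Reagents that add atoms: none
Why: Mitsunobu esterification with SN2 inversion at the secondary allylic carbinol: the carboxylate enters from the unhindered α face used by hydride in step 13, elimination is impossible because C1 bears no hydrogen, SN2′ attack would have to occur at the fully substituted C8, the tertiary C4 alcohol does not react, and the neutral conditions keep the angelate Z.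

Step 15
Reactants: 19 silyl ether angelate
Product: 20 10α-angeloyloxydauc-8-ene-4β,6α-diol
Conditions: HF·pyridine, pyridine, THF, 0 °C → rt
Reagents that add atoms: none
Why: Fluoride-mediated cleavage of the secondary silyl ether under buffered conditions that neither saponify nor isomerise the angelate.

Step 16
Reactants: 20 4β,6α-diol angelate; 21 4-acetoxybenzoyl chloride
Product: 22 6α-(4-acetoxybenzoyloxy)-10α-angeloyloxydauc-8-en-4β-ol
Conditions: Et3N, DMAP, CH2Cl2, rt
Reagents that add atoms: none
Why: DMAP-catalysed acylation of the secondary C6 alcohol, the tertiary C4 alcohol being inert and the phenol being carried as its acetate so that the acyl donor cannot condense with itself.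

Step 17
Reactants: 22 aryl acetate
Product: 23 10α-angeloyloxy-6α-(4-hydroxybenzoyloxy)dauc-8-en-4β-ol (target, CNP0273650.2)
Conditions: pyrrolidine (3 equiv), CH2Cl2, 0 °C
Reagents that add atoms: none
Why: Chemoselective aminolysis of the aryl acetate, whose phenoxide leaving group makes it far more reactive than the two alkyl esters, releases the phenol.

Compound list
1 | acrolein | C=CC=O | starting material
2 | 2-methylallylboronic acid pinacol ester | CC(=C)CB1OC(C)(C)C(C)(C)O1 | starting material
3 | (S)-5-methylhexa-1,5-dien-3-ol | C=C[C@@H](O)CC(C)=C | intermediate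
4 | (S)-5-methylhexa-1,5-dien-3-yl acrylate | C=CC(=O)O[C@H](C=C)CC(C)=C | intermediate
5 | (S)-4-methyl-6-vinyl-5,6-dihydro-2H-pyran-2-one | O=C1C=C(C)C[C@@H](C=C)O1 | intermediate
6 | (4Z,7S)-7-hydroxy-2,5-dimethylnona-1,4,8-trien-3-one | C=C(C)C(=O)/C=C(C)\C[C@H](O)C=C | intermediate
7 | (4Z,7S)-7-(tert-butyldimethylsilyloxy)-2,5-dimethylnona-1,4,8-trien-3-one | C=C(C)C(=O)/C=C(C)\C[C@H](O[Si](C)(C)C(C)(C)C)C=C | intermediate
8 | (S)-4-(tert-butyldimethylsilyloxy)-2,6-dimethylcyclohepta-2,6-dien-1-one | O=C1C=C(C)C[C@H](O[Si](C)(C)C(C)(C)C)C=C1C | intermediate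
9 | bromomagnesium enolate of the 5β-vinyl adduct (6α-OTBS) | Br[Mg]OC1=C(C)[C@H](C=C)[C@@H](O[Si](C)(C)C(C)(C)C)CC(C)=C1 | intermediate
10 | 5-(tert-butyldimethylsilyloxy)-7-(hydroxymethyl)-3,7-dimethyl-6-vinylcyclohept-2-en-1-one (6α-OTBS; 5β-vinyl; 1β-CH3; 1α-CH2OH) | O=C1C=C(C)C[C@H](O[Si](C)(C)C(C)(C)C)[C@@H](C=C)[C@]1(C)CO | intermediate
11 | 3-(tert-butyldimethylsilyloxy)-1,5-dimethyl-7-oxo-2-vinylcyclohept-5-ene-1-carbaldehyde (6α-OTBS; 5β-vinyl; 1β-CH3; 1α-CHO) | O=C1C=C(C)C[C@H](O[Si](C)(C)C(C)(C)C)[C@@H](C=C)[C@]1(C)C=O | intermediate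
12 | 2-acetyl-3-(tert-butyldimethylsilyloxy)-1,5-dimethyl-7-oxocyclohept-5-ene-1-carbaldehyde (6α-OTBS; 5β-acetyl; 1β-CH3; 1α-CHO) | O=C1C=C(C)C[C@H](O[Si](C)(C)C(C)(C)C)[C@@H](C(C)=O)[C@]1(C)C=O | intermediate
13 | 2-hydroxy-6α-(tert-butyldimethylsilyloxy)-11,12,13-trinordauc-8-ene-4,10-dione (either C2 epimer) | O=C1C=C(C)C[C@H](O[Si](C)(C)C(C)(C)C)[C@@H]2[C@]1(C)C(O)CC2=O | intermediate
14 | 6α-(tert-butyldimethylsilyloxy)-11,12,13-trinordauca-2,8-diene-4,10-dione | O=C1C=C(C)C[C@H](O[Si](C)(C)C(C)(C)C)[C@@H]2[C@]1(C)C=CC2=O | intermediate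
15 | 6α-(tert-butyldimethylsilyloxy)-11,12,13-trinordauc-8-ene-4,10-dione | O=C1C=C(C)C[C@H](O[Si](C)(C)C(C)(C)C)[C@@H]2[C@]1(C)CCC2=O | intermediate
16 | 6α-(tert-butyldimethylsilyloxy)-4β-hydroxydauc-8-en-10-one | O=C1C=C(C)C[C@H](O[Si](C)(C)C(C)(C)C)[C@@H]2[C@]1(C)CC[C@@]2(O)C(C)C | intermediate
17 | 6α-(tert-butyldimethylsilyloxy)dauc-8-ene-4β,10β-diol | O[C@H]1C=C(C)C[C@H](O[Si](C)(C)C(C)(C)C)[C@@H]2[C@]1(C)CC[C@@]2(O)C(C)C | intermediate
18 | angelic acid, (Z)-2-methylbut-2-enoic acid | C/C=C(/C)C(=O)O | starting material
19 | 10α-angeloyloxy-6α-(tert-butyldimethylsilyloxy)dauc-8-en-4β-ol | C/C=C(/C)C(=O)O[C@@H]1C=C(C)C[C@H](O[Si](C)(C)C(C)(C)C)[C@@H]2[C@]1(C)CC[C@@]2(O)C(C)C | intermediate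
20 | 10α-angeloyloxydauc-8-ene-4β,6α-diol | C/C=C(/C)C(=O)O[C@@H]1C=C(C)C[C@H](O)[C@@H]2[C@]1(C)CC[C@@]2(O)C(C)C | intermediate
21 | 4-acetoxybenzoyl chloride | CC(=O)Oc1ccc(cc1)C(Cl)=O | starting material
22 | 6α-(4-acetoxybenzoyloxy)-10α-angeloyloxydauc-8-en-4β-ol | C/C=C(/C)C(=O)O[C@@H]1C=C(C)C[C@H](OC(=O)c2ccc(OC(C)=O)cc2)[C@@H]2[C@]1(C)CC[C@@]2(O)C(C)C | intermediate
23 | 10α-angeloyloxy-6α-(4-hydroxybenzoyloxy)dauc-8-en-4β-ol (CNP0273650.2) | C/C=C(/C)C(=O)O[C@@H]1C=C(C)C[C@H](OC(=O)c2ccc(O)cc2)[C@@H]2[C@]1(C)CC[C@@]2(O)C(C)C | target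

Total step count: 17. Longest linear sequence: 17 steps (1 and 2 to 23; 18 and 21 are bought).

Steps most likely to fail

1. Step 14. The displacement at the carbinol carbon next to the quaternary C1 may stall, or the carboxylate may be captured with allylic transposition. The fallback sets out from 16 and returns at 19, and sets C10 by reagent control instead of inversion. CBS reduction of enone 16 ((S)-2-methyl-CBS-oxazaborolidine, catecholborane, toluene, −78 °C) should give the 10α-alcohol F1; this catalyst enantiomer delivers hydride to the β face if the quaternary C1 side acts as the large group, and its antipode is taken otherwise. Angelic acid 18 is converted with 2,4,6-trichlorobenzoyl chloride and Et3N into the mixed anhydride F2, which acylates F1 with retention (DMAP, toluene; Yamaguchi esterification) to give 19.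

2. Step 10. The base may cleave the formyl group from the β-keto aldehyde (retro-Claisen), or enolisation at C5 may erode the trans ring fusion or expel the C6 silyloxy group. The fallback sets out from 12 and returns at 14, closing the same bond under Lewis-acid conditions. TMSOTf and i-Pr2NEt (CH2Cl2, −78 °C) convert the methyl ketone into the trimethylsilyl enol ether F3, which adds in the same flask to the TMSOTf-activated aldehyde (intramolecular Mukaiyama aldol). Mild acidic work-up gives aldol 13, now isolated; MsCl and Et3N give the mesylate F4, and DBU eliminates it to 14.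

3. Step 12. The hindered cyclopentanone may be enolised or reduced by β-hydride transfer, and addition at the C10 enone carbonyl may compete. The fallback sets out from 15 and returns at 16. Isopropenylmagnesium bromide with CeCl3 (THF, −78 °C), a smaller sp2 nucleophile that cannot transfer a β-hydride, should give the isopropenyl carbinol F5. Hydrogenation with RhCl(PPh3)3 and H2 (benzene, rt) then saturates only the 1,1-disubstituted alkene and gives 16.

Further compounds
F1 | step 14 | 6α-(tert-butyldimethylsilyloxy)dauc-8-ene-4β,10α-diol | O[C@@H]1C=C(C)C[C@H](O[Si](C)(C)C(C)(C)C)[C@@H]2[C@]1(C)CC[C@@]2(O)C(C)C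
F2 | step 14 | (Z)-2-methylbut-2-enoic 2,4,6-trichlorobenzoic anhydride | C/C=C(/C)C(=O)OC(=O)c1c(Cl)cc(Cl)cc1Cl
F3 | step 10 | trimethylsilyl enol ether of keto aldehyde 12 | O=C1C=C(C)C[C@H](O[Si](C)(C)C(C)(C)C)[C@@H](C(=C)O[Si](C)(C)C)[C@]1(C)C=O
F4 | step 10 | C2 mesylate of aldol 13 | O=C1C=C(C)C[C@H](O[Si](C)(C)C(C)(C)C)[C@@H]2[C@]1(C)C(OS(C)(=O)=O)CC2=O
F5 | step 12 | 6α-(tert-butyldimethylsilyloxy)-4β-hydroxydauca-8,11-dien-10-one (isopropenyl carbinol) | O=C1C=C(C)C[C@H](O[Si](C)(C)C(C)(C)C)[C@@H]2[C@]1(C)CC[C@@]2(O)C(C)=C
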